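Start with an easy subtraction: take each plateau from the charge.

common to all: starting material 0.20 M; enzyme 40 µM

|  | protic impurity | remark | time |
|---|---|---|---|
| Thursday's | 0.040 M | run made earlier |  |
| Wednesday's | 0.090 M | run made earlier |  |
| flask | 0.0600 M |  | 50 h |

| Thursday's: time / h | Thursday's: target / % | Wednesday's: time / h | Wednesday's: target / % |
|---|---|---|---|
| 4.00 | 85 | 10.0 | 71 |
| 12.0 | 84 | 20.0 | 69 |
| 20.0 | 81 | 30.0 | 68 |
| 30.0 | 87 | 40.0 | 71 |
| 50.0 | 84 | 48.0 | 68 |
| 60.0 | 86 | 60.0 | 67 |

(each reading ± 1.5 percentage points)

1. at 50 h, what has stopped the reaction, if anything has (all of the starting material has reacted / forward and back rates have come level / it is still moving)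
2. target at 50 h, in percent of the starting material charged

Read the two tables column against column. Thursday's run stands flat from its first reading, at 4.00 h, with a mean of 84.5 %. Wednesday's run, with more protic impurity, stands flat lower, at 69.0 %.

Take the missing part, 0.0310 M on Thursday and 0.0620 M on Wednesday, as starting material lost one for one to the impurity. Now count lifetimes: ln(charged over remaining c(protic impurity)) gives 1.49 on Thursday and 1.17 on Wednesday.

Let target made be the clock, not hours. The target made per impurity lifetime, a selectivity factor in reciprocal form, reads 0.113 M and 0.118 M, so carry the mean, 0.116 M.

Assume this flask's starting material ends wholly divided between target and loss. Begin from the mean target of the two runs, 0.154 M. That lets the flask lose 0.0441 M, so my reckoning gives 78.0 %.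

The forecast says all of the starting material has reacted and 78 %, between 75.5 % and 80.5 %, on the ground that “the impurity is depleted as it goes”.

At 50 h the flask gives 77.0 %: all of the starting material has reacted, with 0 % of the starting material left.

    starting material + enzyme → target + enzyme, rate k1*[starting material]*[enzyme]/(1 + ([starting material]/Km1)) (4.64 mM, k = 118 M⁻¹ s⁻¹)
    starting material + protic impurity → quenched substrate (k = 0.00223 M⁻¹ s⁻¹)

This flask falls short of the full charge because the step into quenched substrate acts together with the crowding by starting material in the enzyme's rate law: it gives 77.0 %, against 100 % without that step and 97.4 % without the crowding. The carried quantity turns the flask's target into 26.4 % of the impurity remaining; the flask holds 23.4 %.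

Now assume target per lifetime grows in step with enzyme, which neither run tested. With 1.0 × 10⁻⁴ M of enzyme it becomes 0.289 M, and two passes of the reckoning give 86.4 %; that neighbouring flask gives 85.2 %.

All runs stem from a simulated flask with made-up constants; noise was put on by code.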